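**Plan**

- Locants are those of the target name N-[(1R,4R,4aR,8aS)-4-[(2S,5R)-5-chloro-2,6,6-trimethyloxan-2-yl]-1,6-dimethyl-1,2,3,4,4a,7,8,8a-octahydronaphthalen-1-yl]formamide (oxane O1, C2–C6; decalin C1–C8a).
- Retrosynthetic cuts, in order: N–CHO and C1–CH3 (ketimine plus MeMgBr); C4a–C5 and C8a–C8 of ring A (Diels–Alder); C4a–C8a and C3–C4 of ring B (Robinson annulation with methyl vinyl ketone); the decalin C4–oxane C2 bond (allylation of an oxocarbenium ion); last the oxane bonds C4–C5 and O1–C6 ([4+2]).
- Forward: the oxane arises first, as a dihydropyran; then its quaternary C2, ring B, ring A, and the C1 amine last.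
- Enabling feature: the oxane edge O1–C2(CH3)–C3–C4 is methyl vinyl ketone read as a 1-oxadiene, and the edge C5H(Cl)–C6(CH3)2 is 1-chloro-2-methylpropene. The two methyl groups on C6 let that carbon carry the positive charge that O1 captures, so oxygen goes to C6 and carbon to C5.
- Stereochemistry: oxane C5 from the chiral acid in the [4+2]; oxane C2 by axial attack trans to chlorine; decalin C4 from the prolinol catalyst; C4a and C8a from a cis, anti Diels–Alder reaction; C1 by delivery of methyl to the convex face of a ketimine.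

Key step: step 1

Remark: the sense of induction of the chiral acid in step 1 cannot be assigned from precedent; the acid enantiomer is chosen to deliver the drawn configuration of 3.

**Route**

Step 1
Reactants: 1 methyl vinyl ketone (but-3-en-2-one); 2 1-chloro-2-methylprop-1-ene
Product: 3 (3R)-3-chloro-2,2,6-trimethyl-3,4-dihydro-2H-pyran
Conditions: 3,3'-bis(2,4,6-triisopropylphenyl)-1,1'-binaphthyl-2,2'-diyl N-(trifluoromethylsulfonyl)phosphoramide (5 mol %, the enantiomer that furnishes the (3R) product), 2 (10 equiv), toluene, −60 → −30 °C, slow addition of 1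
Reagents that add atoms: none
Why: Proposed new method: the chiral acid protonates the carbonyl oxygen of s-cis 1, the CHCl carbon of 2 adds to the terminal CH2, and the developing tertiary, chlorine-bridged cation at CMe2 is captured by the enol oxygen, so that 1 acts as a 1-oxadiene and 2 as the 2π partner in an asynchronous inverse-electron-demand oxa-Diels–Alder reaction. The closest known reaction types are the thermal and Lewis-acid [4+2] reactions of vinyl ketones with isobutene-type alkenes and the N-triflylphosphoramide-catalysed Diels–Alder reactions of alkyl vinyl ketones. The dihydropyran closes as a six-membered ring in the [4+2] mode (in the stepwise limit, capture of the tertiary cation by the enol oxygen). The only new stereocentre, the CHCl carbon, is to be set by the catalyst, whose counter-anion is hydrogen-bonded to the protonated carbonyl and should differentiate the two faces of the alkene as its CMe2 end approaches the oxygen. The step needs regioselectivity (oxygen to CMe2, carbon to CHCl), secured by the two cation-stabilising methyl groups, and it needs chemoselectivity over self-cycloaddition and polymerisation of 1, secured by slow addition of 1 to excess 2.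

Step 2
Reactants: 3 (3R)-3-chloro-2,2,6-trimethyl-3,4-dihydro-2H-pyran
Product: 5 (3R,6S)-3-chloro-2,2,6-trimethyl-6-(prop-2-en-1-yl)oxane, via methyl ketal 4 (not isolated)
Conditions: MeOH, PPTS (cat.), 0 °C; evaporate; allylSiMe3, Me3SiOTf (0.2 equiv), CH2Cl2, −78 °C
Reagents that add atoms: allyltrimethylsilane, C=CC[Si](C)(C)C
Why: Acid-catalysed addition of methanol to the enol ether gives the ketal, Me3SiOTf ionises it to the tertiary oxocarbenium ion, and allyltrimethylsilane adds (Hosomi–Sakurai allylation) along the axial trajectory of the half-chair in which chlorine is pseudoaxial (electrostatically favoured and anti to the pseudoaxial methyl of the CMe2 group), so the allyl group should end trans to chlorine and the new quaternary centre is S.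

Step 3
Reactants: 5 (3R,6S)-3-chloro-2,2,6-trimethyl-6-(prop-2-en-1-yl)oxane
Product: 6 2-[(2S,5R)-5-chloro-2,6,6-trimethyloxan-2-yl]acetaldehyde
Conditions: O3, CH2Cl2, −78 °C; then Me2S
Reagents that add atoms: ozone, [O-][O+]=O
Why: Ozonolysis of the terminal alkene with reductive work-up; the ether and the secondary chloride are inert and no stereocentre is touched.

Step 4
Reactants: 6 2-[(2S,5R)-5-chloro-2,6,6-trimethyloxan-2-yl]acetaldehyde; 1 methyl vinyl ketone
Product: 8 (4R)-4-[(2S,5R)-5-chloro-2,6,6-trimethyloxan-2-yl]cyclohex-2-en-1-one, via keto aldehyde 7 (not isolated)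
Conditions: (S)-2-[diphenyl(trimethylsilyloxy)methyl]pyrrolidine (10 mol %), PhCO2H (10 mol %), 1 (2 equiv), CH2Cl2, 0 °C → rt; then p-TsOH·H2O (cat.), toluene, 50 °C
Reagents that add atoms: none
Why: Enamine Michael addition to methyl vinyl ketone, in which the enone approaches the enamine face remote from the CPh2OSiMe3 group (catalyst control; S in 7, R in 8), followed by acid-mediated intramolecular aldol condensation, i.e. an organocatalytic Robinson annulation that builds ring B.

Step 5
Reactants: 9 bis(trimethylsilyl)methane; 1 methyl vinyl ketone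
Product: 11 (E)-trimethyl(2-methylbuta-1,3-dien-1-yl)silane, via lithiated bis(trimethylsilyl)methane 10 (not isolated)
Conditions: t-BuLi, THF/HMPA, −78 °C; then 1, −78 → 20 °C
Reagents that add atoms: none
Why: Peterson olefination: the bis(silyl)carbanion adds 1,2 to the ketone and the β-silyl alkoxide loses Me3SiO– to give the vinylsilane; only the E isomer can reach the s-cis conformation needed in step 6, so a Z fraction is simply left behind.

Step 6
Reactants: 8 (4R)-4-[(2S,5R)-5-chloro-2,6,6-trimethyloxan-2-yl]cyclohex-2-en-1-one; 11 (E)-trimethyl(2-methylbuta-1,3-dien-1-yl)silane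
Product: 13 (4R,4aS,8aS)-4-[(2S,5R)-5-chloro-2,6,6-trimethyloxan-2-yl]-6-methyl-3,4,4a,7,8,8a-hexahydronaphthalen-1(2H)-one, via allylsilane 12 (not isolated)
Conditions: EtAlCl2 (30 mol %), toluene, −40 → 0 °C; then CF3CO2H, CH2Cl2, 0 °C
Reagents that add atoms: none
Why: Lewis-acid-catalysed Diels–Alder reaction in which the diene adds suprafacially to the enone face opposite the oxanyl group (cis ring fusion, sets C4a and C8a), with the methyl-bearing diene carbon para to the carbonyl-bearing carbon so that silicon sits on C5; protodesilylation of the allylsilane (SE2′) then places the double bond at C5=C6.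

Step 7
Reactants: 13 (4R,4aS,8aS)-4-[(2S,5R)-5-chloro-2,6,6-trimethyloxan-2-yl]-6-methyl-3,4,4a,7,8,8a-hexahydronaphthalen-1(2H)-one
Product: 14 (R)-N-[(4R,4aR,8aS)-4-[(2S,5R)-5-chloro-2,6,6-trimethyloxan-2-yl]-6-methyl-3,4,4a,7,8,8a-hexahydronaphthalen-1(2H)-ylidene]-2-methylpropane-2-sulfinamide
Conditions: Ti(OEt)4 (2 equiv), THF, 40 °C
Reagents that add atoms: (R)-2-methylpropane-2-sulfinamide, CC(C)(C)[S@](N)=O
Why: Titanium-mediated condensation of a ketone with tert-butanesulfinamide to the N-sulfinyl ketimine, run at mild temperature so that the cis ring fusion next to the C=N bond should not equilibrate.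

Step 8
Reactants: 14 the N-sulfinyl ketimine of step 7
Product: 15 (R)-N-[(1R,4R,4aR,8aS)-4-[(2S,5R)-5-chloro-2,6,6-trimethyloxan-2-yl]-1,6-dimethyl-1,2,3,4,4a,7,8,8a-octahydronaphthalen-1-yl]-2-methylpropane-2-sulfinamide
Conditions: MeMgBr, toluene/Et2O, −40 °C
Reagents that add atoms: methylmagnesium bromide, C[Mg]Br
Why: 1,2-Addition of a Grignard reagent to an N-sulfinyl ketimine; methyl should enter axially from the convex face of the cis-fused bicycle, anti to the axial C8a–C8 bond, which places methyl axial and nitrogen equatorial at C1 (R), the sulfinyl group serving as activator and nitrogen protection.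

Step 9
Reactants: 15 the sulfinamide of step 8
Product: 17 N-[(1R,4R,4aR,8aS)-4-[(2S,5R)-5-chloro-2,6,6-trimethyloxan-2-yl]-1,6-dimethyl-1,2,3,4,4a,7,8,8a-octahydronaphthalen-1-yl]formamide, via amine hydrochloride 16 (not isolated)
Conditions: HCl (4 M in dioxane), MeOH, 0 °C; evaporate; Et3N, HCO2CH2CF3, THF, 50 °C
Reagents that add atoms: 2,2,2-trifluoroethyl formate, O=COCC(F)(F)F
Why: Acidic methanolysis of the N–S bond followed by N-formylation of the hindered primary amine with an activated formate ester; no stereocentre is involved.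

**Compound list**

1 | methyl vinyl ketone (but-3-en-2-one) | CC(=O)C=C | starting material
2 | 1-chloro-2-methylprop-1-ene | CC(C)=CCl | starting material
3 | (3R)-3-chloro-2,2,6-trimethyl-3,4-dihydro-2H-pyran | CC1=CC[C@@H](Cl)C(C)(C)O1 | intermediate
4 | (3R)-3-chloro-6-methoxy-2,2,6-trimethyloxane (both C6 epimers) | COC1(C)CC[C@@H](Cl)C(C)(C)O1 | intermediate (not isolated)
5 | (3R,6S)-3-chloro-2,2,6-trimethyl-6-(prop-2-en-1-yl)oxane | C=CC[C@]1(C)CC[C@@H](Cl)C(C)(C)O1 | intermediate
6 | 2-[(2S,5R)-5-chloro-2,6,6-trimethyloxan-2-yl]acetaldehyde | O=CC[C@]1(C)CC[C@@H](Cl)C(C)(C)O1 | intermediate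
7 | (2S)-2-[(2S,5R)-5-chloro-2,6,6-trimethyloxan-2-yl]-5-oxohexanal | CC(=O)CC[C@H](C=O)[C@]1(C)CC[C@@H](Cl)C(C)(C)O1 | intermediate (not isolated)
8 | (4R)-4-[(2S,5R)-5-chloro-2,6,6-trimethyloxan-2-yl]cyclohex-2-en-1-one | O=C1C=C[C@H]([C@]2(C)CC[C@@H](Cl)C(C)(C)O2)CC1 | intermediate
9 | bis(trimethylsilyl)methane | C[Si](C)(C)C[Si](C)(C)C | starting material
10 | [bis(trimethylsilyl)methyl]lithium | C[Si](C)(C)C([Li])[Si](C)(C)C | intermediate (not isolated)
11 | (E)-trimethyl(2-methylbuta-1,3-dien-1-yl)silane | C[Si](C)(C)/C=C(C)/C=C | intermediate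
12 | (4R,4aS,8aS)-4-[(2S,5R)-5-chloro-2,6,6-trimethyloxan-2-yl]-6-methyl-5-(trimethylsilyl)-3,4,4a,5,8,8a-hexahydronaphthalen-1(2H)-one (C5 epimers) | CC1=CC[C@@H]2C(=O)CC[C@@H]([C@]3(C)CC[C@@H](Cl)C(C)(C)O3)[C@@H]2C1[Si](C)(C)C | intermediate (not isolated)
13 | (4R,4aS,8aS)-4-[(2S,5R)-5-chloro-2,6,6-trimethyloxan-2-yl]-6-methyl-3,4,4a,7,8,8a-hexahydronaphthalen-1(2H)-one | CC1=C[C@H]2[C@H]([C@]3(C)CC[C@@H](Cl)C(C)(C)O3)CCC(=O)[C@H]2CC1 | intermediate
14 | (R)-N-[(4R,4aR,8aS)-4-[(2S,5R)-5-chloro-2,6,6-trimethyloxan-2-yl]-6-methyl-3,4,4a,7,8,8a-hexahydronaphthalen-1(2H)-ylidene]-2-methylpropane-2-sulfinamide | CC1=C[C@H]2[C@H]([C@]3(C)CC[C@@H](Cl)C(C)(C)O3)CCC(=N[S@](=O)C(C)(C)C)[C@H]2CC1 | intermediate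
15 | (R)-N-[(1R,4R,4aR,8aS)-4-[(2S,5R)-5-chloro-2,6,6-trimethyloxan-2-yl]-1,6-dimethyl-1,2,3,4,4a,7,8,8a-octahydronaphthalen-1-yl]-2-methylpropane-2-sulfinamide | CC1=C[C@H]2[C@H]([C@]3(C)CC[C@@H](Cl)C(C)(C)O3)CC[C@@](C)(N[S@](=O)C(C)(C)C)[C@H]2CC1 | intermediate
16 | (1R,4R,4aR,8aS)-4-[(2S,5R)-5-chloro-2,6,6-trimethyloxan-2-yl]-1,6-dimethyl-1,2,3,4,4a,7,8,8a-octahydronaphthalen-1-aminium chloride | CC1=C[C@H]2[C@H]([C@]3(C)CC[C@@H](Cl)C(C)(C)O3)CC[C@@](C)([NH3+])[C@H]2CC1.[Cl-] | intermediate (not isolated)
17 | N-[(1R,4R,4aR,8aS)-4-[(2S,5R)-5-chloro-2,6,6-trimethyloxan-2-yl]-1,6-dimethyl-1,2,3,4,4a,7,8,8a-octahydronaphthalen-1-yl]formamide | CC1=C[C@H]2[C@H]([C@]3(C)CC[C@@H](Cl)C(C)(C)O3)CC[C@@](C)(NC=O)[C@H]2CC1 | target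

**Count and risks**

Total steps: 9. Longest linear sequence: 8 (steps 1, 2, 3, 4, 6, 7, 8, 9); step 5 is a side branch.

Steps most likely to fail:

1. Step 1 (proposed new method). The chloroalkene may be too weak a nucleophile for the protonated enone, so that polymerisation and self-cycloaddition of 1 prevail. The acid may also be sequestered by the basic enol ether product, and the two faces of the alkene may be poorly differentiated. The fallback uses known chemistry, sets out from 1 and returns at 5. Copper-catalysed conjugate addition of 2-methylprop-1-enylmagnesium bromide to 1 (CuI cat., Me3SiCl, THF, −78 °C) gives 6-methylhept-5-en-2-one F1. Catalytic asymmetric allylboration of this ketone (2-allyl-1,3,2-dioxaborinane, (R)-3,3'-dibromo-1,1'-bi-2-naphthol cat., t-BuOH, toluene) gives (4S)-4,8-dimethylnona-1,7-dien-4-ol F2, with the quaternary centre set by the catalyst. Chloroetherification of the trisubstituted alkene (chlorodiethylsulfonium hexachloroantimonate, Et2SCl·SbCl6, CH2Cl2, −78 °C) through a chair-like anti addition then closes the oxane to 5; its chloro epimer is removed by chromatography.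

2. Step 2. The tertiary oxocarbenium ion may eliminate back to enol ethers, and facial selectivity may be poor because the axial approach favoured by chlorine is opposed by the syn-axial methyl of the CMe2 group. The fallback sets out from 3 and returns at 6; it closes the O–C bond at the quaternary carbon last instead of forming the C–C bond on a cation. Aqueous acid (HCl, THF/H2O) hydrolyses 3 to (5R)-5-chloro-6-hydroxy-6-methylheptan-2-one F3. Wittig methylenation (Ph3P=CH2, THF) gives (3R)-3-chloro-2,6-dimethylhept-6-en-2-ol F4. Iodoetherification (I2, NaHCO3, MeCN, 0 °C) through a chair with chlorine and the iodomethyl group equatorial gives (3R,6S)-3-chloro-6-(iodomethyl)-2,2,6-trimethyloxane F5. Radical cyanation with tert-butyl isocyanide ((Me3Si)3SiH, azobisisobutyronitrile, benzene, 80 °C) gives 2-[(2S,5R)-5-chloro-2,6,6-trimethyloxan-2-yl]acetonitrile F6. Reduction with i-Bu2AlH (CH2Cl2, −78 °C, then aqueous acid) gives 6.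

3. Step 6. The cycloaddition may be slow at the hindered β-carbon and lose regiocontrol, and the Lewis acid may strip silicon from the diene or equilibrate the ring fusion. The fallback sets out from 7, which is isolated instead of being cyclised, and returns at 13; it builds both rings by an intramolecular Diels–Alder reaction whose regiochemistry is fixed by the tether. Wittig reaction of the aldehyde of 7 with 2-methylallylidene(triphenyl)phosphorane (THF, −78 °C; I2-catalysed equilibration to the E isomer) gives (5R,6E)-5-[(2S,5R)-5-chloro-2,6,6-trimethyloxan-2-yl]-8-methylnona-6,8-dien-2-one F7. Kinetic enolisation at the methyl group (LDA, −78 °C) and a Mannich reaction with dimethylmethyleneammonium iodide gives (6R,7E)-6-[(2S,5R)-5-chloro-2,6,6-trimethyloxan-2-yl]-1-(dimethylamino)-9-methyldeca-7,9-dien-3-one F8. N-Methylation (MeI) and elimination (NaHCO3) give (6R,7E)-6-[(2S,5R)-5-chloro-2,6,6-trimethyloxan-2-yl]-9-methyldeca-1,7,9-trien-3-one F9. This cyclises on warming in toluene (or with Me2AlCl at low temperature) to 13.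

Further compounds
F1 | step 1 | 6-methylhept-5-en-2-one | CC(=O)CCC=C(C)C
F2 | step 1 | (4S)-4,8-dimethylnona-1,7-dien-4-ol | C=CC[C@@](C)(O)CCC=C(C)C
F3 | step 2 | (5R)-5-chloro-6-hydroxy-6-methylheptan-2-one | CC(=O)CC[C@@H](Cl)C(C)(C)O
F4 | step 2 | (3R)-3-chloro-2,6-dimethylhept-6-en-2-ol | C=C(C)CC[C@@H](Cl)C(C)(C)O
F5 | step 2 | (3R,6S)-3-chloro-6-(iodomethyl)-2,2,6-trimethyloxane | IC[C@]1(C)CC[C@@H](Cl)C(C)(C)O1
F6 | step 2 | 2-[(2S,5R)-5-chloro-2,6,6-trimethyloxan-2-yl]acetonitrile | N#CC[C@]1(C)CC[C@@H](Cl)C(C)(C)O1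
F7 | step 6 | (5R,6E)-5-[(2S,5R)-5-chloro-2,6,6-trimethyloxan-2-yl]-8-methylnona-6,8-dien-2-one | CC(=O)CC[C@H](/C=C/C(C)=C)[C@]1(C)CC[C@@H](Cl)C(C)(C)O1
F8 | step 6 | (6R,7E)-6-[(2S,5R)-5-chloro-2,6,6-trimethyloxan-2-yl]-1-(dimethylamino)-9-methyldeca-7,9-dien-3-one | CN(C)CCC(=O)CC[C@H](/C=C/C(C)=C)[C@]1(C)CC[C@@H](Cl)C(C)(C)O1
F9 | step 6 | (6R,7E)-6-[(2S,5R)-5-chloro-2,6,6-trimethyloxan-2-yl]-9-methyldeca-1,7,9-trien-3-one | C=CC(=O)CC[C@H](/C=C/C(C)=C)[C@]1(C)CC[C@@H](Cl)C(C)(C)O1
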